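The route rests on one disconnection, the C5–C10 bond of the decalin: rings A and B are the ten-membered ring of germacrone folded across that bond. A Lewis acid opens a C1–C10 epoxide at C10 while C5 of the (E)-C4=C5 alkene attacks across the ring; this single event closes both six-membered rings, sets C5 and C10, and leaves a 3-ene for β-face cis-dioxygenation. The feature exploited is that the C10 methyl, the C4 methyl and the three-carbon unit on C7 beside the C8 ketone of rings A and B are already in place in germacrone. The precursor is (1R,10R)-1,10-epoxygermacrone, a trans-epoxide that keeps the C4=C5 alkene and the C7=C11 enone.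

Key step: step 2

Remark on the chemistry: eudesmane numbering is used for every decalin and for the ten-membered ring, β is the face of the C10 methyl group, and the D-fructose-derived Shi ketone is assumed to give the (1R,10R)-epoxide because it gives (R,R)-epoxides from open-chain (E)-trisubstituted alkenes.

Step 1
Reactants: 1 germacrone
Product: 2 (1R,10R)-1,10-epoxygermacrone
Conditions: D-fructose-derived Shi ketone, Oxone (2KHSO5·KHSO4·K2SO4, added in portions), NaHCO3, MeCN–aq. Na2EDTA, 0 °C, pH 7–8; chromatography to remove the 4,5-epoxide and unreacted 1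
Reagents that add atoms: potassium peroxymonosulfate (active part of Oxone), [K+].[O-]S(=O)(=O)OO
Why: Shi asymmetric epoxidation by the chiral dioxirane formed from the ketone and KHSO5: the electrophilic oxidant leaves the electron-poor C7=C11 enone alkene alone, syn oxygen transfer to the outer face of the (E)-C1=C10 alkene sets C1 and C10 together, the spiro transition state is expected to select the ring conformer that leads to the (1R,10R)-epoxide (the planar-chiral conformers of 1 interconvert rapidly), and the near-neutral buffer is chosen because the β,γ-epoxy ketone would open by β-elimination at higher pH.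

Step 2
Reactants: 2 (1R,10R)-1,10-epoxygermacrone
Product: 4 1β-hydroxyeudesma-3,7(11)-dien-8-one, via eudesm-4-yl cation 3 (not isolated)
Conditions: BF3·OEt2 (0.3 equiv), CH2Cl2, −78 → −20 °C; Et3N, then aq. NaHCO3
Reagents that add atoms: none
Why: BF3 coordinates the epoxide oxygen and weakens the tertiary C10–O bond, and C5 of the (E)-C4=C5 alkene, held over C10 in the crossed chair–chair conformer, attacks C10 from the side opposite the leaving oxygen, so that C5–C10 forms while C1 keeps its oxygen; the tertiary cation 3 then loses the axial C3 proton. The closest known reaction type is the acid-induced transannular cation–olefin cyclisation of germacra-1(10),4-diene 1(10)-epoxides to 1-hydroxyeudesmanes. Ring A (C1–C2–C3–C4–C5–C10) closes 6-endo-trig with respect to the alkene, because the cationic C4 stays inside it, and ring B (C5–C6–C7–C8–C9–C10) closes 6-exo-trig, with C4 outside it and the breaking C10–O bond exocyclic to it. C10 is set by inversion at the epoxide carbon, so the (10R)-epoxide gives the β-methyl, and C5 is set by the (E)-alkene geometry and the chair–chair fold, which place its hydrogen α and the ring fusion trans; the C1 carbinol centre is carried through unchanged as the equatorial 1β-hydroxyl. The step needs attack from C5 and not C4, which Markovnikov polarity secures (tertiary C4 cation, 6/6 instead of 5/7 ring system), and proton loss towards C3 and not C15 or C5, which is only kinetically controlled at low temperature, so the 4(15)- and 4-ene isomers are expected by-products to be removed on AgNO3-impregnated silica gel. The C7=C11 enone alkene is too electron-poor to intercept the cation, and water is excluded so that C4 is not captured as the 4α-alcohol.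

Step 3
Reactants: 4 1β-hydroxyeudesma-3,7(11)-dien-8-one
Product: 5 1β-(imidazol-1-ylthiocarbonyloxy)eudesma-3,7(11)-dien-8-one
Conditions: 1,1'-thiocarbonyldiimidazole, DMAP (cat.), ClCH2CH2Cl, 70 °C
Reagents that add atoms: 1,1'-thiocarbonyldiimidazole, S=C(n1ccnc1)n1ccnc1
Why: Thioacylation of the equatorial secondary 1β-hydroxyl by acyl transfer (first stage of a Barton–McCombie deoxygenation) under base-free conditions that spare the enolisable enone and the 3-ene; no stereocentre is touched.

Step 4
Reactants: 5 1β-(imidazol-1-ylthiocarbonyloxy)eudesma-3,7(11)-dien-8-one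
Product: 6 eudesma-3,7(11)-dien-8-one
Conditions: Bu3SnH, AIBN (cat.), toluene, 100 °C
Reagents that add atoms: none
Why: Barton–McCombie radical deoxygenation: the stannyl radical adds to sulfur, the C1–O bond breaks to a secondary C1 radical and hydrogen transfer from Bu3SnH gives the C1 methylene, which removes the C1 stereocentre while C5 and C10 are untouched and the trisubstituted 3-ene and the tetrasubstituted enone stay out of the chain.

Step 5
Reactants: 6 eudesma-3,7(11)-dien-8-one
Product: 9 4β-acetoxy-3β-hydroxyeudesm-7(11)-en-8-one, via 3α-iodo-4β-acetate 7 (not isolated), via β-face dioxolan-2-ylium ion 8 (not isolated)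
Conditions: I2 (1 equiv), AgOAc (2 equiv), AcOH, rt, dark; then H2O, 90 °C; filtration, neutral work-up, prompt use
Reagents that add atoms: silver acetate, CC(=O)[O-].[Ag+]; water, O
Why: Woodward cis-hydroxylation: iodine adds to the α face of the 3-ene (the β face at C4 is screened by the axial C10 methyl), acetate opens the iodonium ion trans-diaxially at the tertiary C4 to give 7, the 4β-acetate then displaces the axial 3α-iodide with silver assistance to give cation 8, and water adds to its acetal carbon, the tetrahedral adduct being expected to open to the axial ester on the more hindered C4 oxygen and the free equatorial C3 hydroxyl, so that C4 (β-OAc, α-CH3) is set by the anti opening and C3 (β-OH) by inversion.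

Step 6
Reactants: 10 angelic acid
Product: 11 angelic 2,4,6-trichlorobenzoic anhydride
Conditions: 2,4,6-trichlorobenzoyl chloride, Et3N, toluene, 0 °C → rt; filtered, used as solution
Reagents that add atoms: 2,4,6-trichlorobenzoyl chloride, O=C(Cl)c1c(Cl)cc(Cl)cc1Cl
Why: Formation of a Yamaguchi-type mixed anhydride by acylation of the triethylammonium carboxylate at room temperature, conditions under which the (Z)-alkene of angelic acid should not isomerise.

Step 7
Reactants: 9 4β-acetoxy-3β-hydroxyeudesm-7(11)-en-8-one; 11 angelic 2,4,6-trichlorobenzoic anhydride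
Product: 12 4β-acetoxy-3β-angeloyloxyeudesm-7(11)-en-8-one
Conditions: 11 (3 equiv), Et3N (1 equiv), toluene, 80 °C, no DMAP
Reagents that add atoms: none
Why: Esterification by acyl transfer from the mixed anhydride, in which the alcohol attacks the angeloyl carbonyl because the aroyl carbonyl is shielded by two ortho chlorines; leaving out a nucleophilic catalyst keeps the (Z)-geometry (no addition–elimination to the tiglate), prompt acylation of the C3 hydroxyl forestalls acetyl migration from O4 to O3, and C3 keeps its configuration because its C–O bond is not broken.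

Step 8
Reactants: 12 4β-acetoxy-3β-angeloyloxyeudesm-7(11)-en-8-one
Product: 13 4β-acetoxy-3β-angeloyloxy-8-(trimethylsilyloxy)eudesma-7,11-diene
Conditions: TMSOTf, Et3N, CH2Cl2, −78 → 0 °C; pentane, cold aq. NaHCO3 wash; used crude
Reagents that add atoms: trimethylsilyl trifluoromethanesulfonate, C[Si](C)(C)OS(=O)(=O)C(F)(F)F
Why: Soft enolisation: TMSOTf silylates the enone oxygen and Et3N removes a proton from an isopropylidene methyl group, which is more accessible than the C9 hydrogens next to the quaternary C10, to give the through-conjugated 8-silyloxy-7,11-diene; the esters should not be enolised at this temperature and no stereocentre is involved.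

Step 9
Reactants: 13 4β-acetoxy-3β-angeloyloxy-8-(trimethylsilyloxy)eudesma-7,11-diene
Product: 16 4β-acetoxy-3β-angeloyloxy-7α-hydroxyeudesm-11-en-8-one (target CNP0381775.1), via silyloxy epoxide 14 (not isolated), via 7α-silyloxy ketone 15 (not isolated)
Conditions: mCPBA (1.1 equiv), hexane–CH2Cl2, −20 → 0 °C; then 1 M HCl, THF, 0 °C
Reagents that add atoms: 3-chloroperbenzoic acid (mCPBA), O=C(OO)c1cccc(Cl)c1
Why: Rubottom oxidation: the peracid epoxidises the tetrasubstituted silyl enol ether C7=C8, the most electron-rich alkene present (the C11=C12 alkene is twisted out of conjugation by allylic strain and the angelate alkene is electron-poor), on the α face because the axial C10 methyl screens the β face at C8, epoxide 14 opens with 1,4-silyl shift to 15 and dilute acid cleaves the tertiary silyl ether, so C7 is set as α-hydroxyl with the isopropenyl group equatorial.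

Compound list
1 | germacrone, (E,E)-germacra-1(10),4,7(11)-trien-8-one | CC(C)=C1C/C=C(C)/CC/C=C(C)/CC1=O | starting material
2 | (1R,10R)-1,10-epoxygermacrone, trans-epoxide with (E)-C4=C5 and C7=C11 enone retained | CC(C)=C1C/C=C(C)/CC[C@H]2O[C@]2(C)CC1=O | intermediate
3 | eudesm-4-yl cation with 1β-O–BF3 alkoxide, 5αH, 10β-methyl (formed in the flask) | CC(C)=C1C[C@@H]2[C@](C)([C@H](O[B-](F)(F)F)CC[C+]2C)CC1=O | intermediate
4 | 1β-hydroxyeudesma-3,7(11)-dien-8-one, trans-decalin, 5αH, 10β-methyl | CC(C)=C1C[C@@H]2[C@](C)([C@H](O)CC=C2C)CC1=O | intermediate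
5 | 1β-(imidazol-1-ylthiocarbonyloxy)eudesma-3,7(11)-dien-8-one | CC(C)=C1C[C@@H]2[C@](C)([C@H](OC(=S)n3ccnc3)CC=C2C)CC1=O | intermediate
6 | eudesma-3,7(11)-dien-8-one, 5αH, 10β-methyl | CC(C)=C1C[C@@H]2[C@](C)(CCC=C2C)CC1=O | intermediate
7 | 4β-acetoxy-3α-iodoeudesm-7(11)-en-8-one, 4α-methyl (formed in the flask) | CC(C)=C1C[C@@H]2[C@](C)(CC[C@@H](I)[C@]2(C)OC(C)=O)CC1=O | intermediate
8 | 2-methyl-1,3-dioxolan-2-ylium acetate fused at O3β/O4β of eudesm-7(11)-en-8-one (formed in the flask) | CC(C)=C1C[C@@H]2[C@](C)(CC[C@@H]3OC(C)=[O+][C@@]32C)CC1=O.CC(=O)[O-] | intermediate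
9 | 4β-acetoxy-3β-hydroxyeudesm-7(11)-en-8-one, 4α-methyl | CC(C)=C1C[C@@H]2[C@](C)(CC[C@H](O)[C@]2(C)OC(C)=O)CC1=O | intermediate
10 | angelic acid, (Z)-2-methylbut-2-enoic acid | C/C=C(/C)C(=O)O | starting material
11 | angelic 2,4,6-trichlorobenzoic anhydride | C/C=C(/C)C(=O)OC(=O)c1c(Cl)cc(Cl)cc1Cl | intermediate
12 | 4β-acetoxy-3β-angeloyloxyeudesm-7(11)-en-8-one | CC(C)=C1C[C@@H]2[C@](C)(CC[C@H](OC(=O)/C(C)=C\C)[C@]2(C)OC(C)=O)CC1=O | intermediate
13 | 4β-acetoxy-3β-angeloyloxy-8-(trimethylsilyloxy)eudesma-7,11-diene | C=C(C)C=1C[C@@H]2[C@](C)(CC[C@H](OC(=O)/C(C)=C\C)[C@]2(C)OC(C)=O)CC=1O[Si](C)(C)C | intermediate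
14 | 4β-acetoxy-3β-angeloyloxy-7α,8α-epoxy-8β-(trimethylsilyloxy)eudesm-11-ene (formed in the flask) | C=C(C)[C@@]13C[C@@H]2[C@](C)(CC[C@H](OC(=O)/C(C)=C\C)[C@]2(C)OC(C)=O)C[C@]1(O[Si](C)(C)C)O3 | intermediate
15 | 4β-acetoxy-3β-angeloyloxy-7α-(trimethylsilyloxy)eudesm-11-en-8-one (formed in the flask) | C=C(C)[C@@]1(O[Si](C)(C)C)C[C@@H]2[C@](C)(CC[C@H](OC(=O)/C(C)=C\C)[C@]2(C)OC(C)=O)CC1=O | intermediate
16 | 4β-acetoxy-3β-angeloyloxy-7α-hydroxyeudesm-11-en-8-one, 4α-methyl, 5αH, 10β-methyl, 7β-isopropenyl | C=C(C)[C@@]1(O)C[C@@H]2[C@](C)(CC[C@H](OC(=O)/C(C)=C\C)[C@]2(C)OC(C)=O)CC1=O | target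

Total step count: 9
Longest linear sequence: 8 steps (steps 1–5 and 7–9 from germacrone; step 6 is a one-step side branch)

Steps most likely to fail

Step 1. The oxidant may discriminate poorly between the two trisubstituted alkenes, the catalyst may select the enantiotopic faces of the flexible ring poorly, and the β,γ-epoxy ketone may open by β-elimination during the reaction. Fallback: starting from 1, epoxidation with mCPBA (CH2Cl2, 0 °C) and removal of the 4,5-epoxide should give racemic trans-1,10-epoxygermacrone F1. Preparative HPLC on an amylose tris(3,5-dimethylphenylcarbamate) phase then separates the enantiomers. The (1R,10R)-enantiomer, assigned by crystallography of a derivative, is compound 2, where the route is rejoined. Asymmetric catalysis is thus replaced by resolution.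

Step 2. Proton loss from the C4 cation may go towards C15 or C5 instead of C3, so that the material is spread over three alkene isomers. Fallback: starting from 2, the same C5–C10 bond is closed homolytically with Cp2TiCl (trivalent titanium, made from Cp2TiCl2 and Mn dust, THF, rt). The epoxide opens to the tertiary C10 radical, which adds to C5. The C4 radical is trapped by a second trivalent titanium and loses a methyl hydrogen, a termination that in this reaction class gives the exocyclic alkene, here 1β-hydroxyeudesma-4(15),7(11)-dien-8-one F2. Isomerisation with RhCl3·3H2O (cat.) in EtOH at 70 °C, conditions under which a trisubstituted ring alkene normally persists, should move the alkene to C3=C4 and return the route to compound 4.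

Step 9. Oxygen transfer may go to the terminal carbon C12 of the dienol silane instead of C7, or the silane may be hydrolysed back to 12 before it is oxidised. Fallback: starting from 13, PhSeCl (CH2Cl2, −78 °C) is used because this electrophile attacks O-silylated dienolates at the terminal carbon. It should give 4β-acetoxy-3β-angeloyloxy-12-(phenylselanyl)eudesm-7(11)-en-8-one F3, of which either alkene geometry serves. Oxidation with H2O2 and pyridine (CH2Cl2, 0 °C) gives the allylic selenoxide F4. Its [2,3]-sigmatropic shift carries oxygen from selenium to C7 and moves the alkene to C11=C12, giving the C7 selenenate F5, and hydrolysis of F5 gives compound 16. The site preference that would defeat the peracid route is the one this sequence needs.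

Further compounds
F1 | step 1 | racemic trans-1,10-epoxygermacrone (2 and its enantiomer) | CC(C)=C1C/C=C(C)/CC[C@H]2O[C@]2(C)CC1=O.CC(C)=C1C/C=C(C)/CC[C@@H]2O[C@@]2(C)CC1=O
F2 | step 2 | 1β-hydroxyeudesma-4(15),7(11)-dien-8-one | CC(C)=C1C[C@@H]2[C@](C)([C@H](O)CCC2=C)CC1=O
F3 | step 9 | 4β-acetoxy-3β-angeloyloxy-12-(phenylselanyl)eudesm-7(11)-en-8-one | CC(C[Se]c3ccccc3)=C1C[C@@H]2[C@](C)(CC[C@H](OC(=O)/C(C)=C\C)[C@]2(C)OC(C)=O)CC1=O
F4 | step 9 | 4β-acetoxy-3β-angeloyloxy-12-(phenylseleninyl)eudesm-7(11)-en-8-one | CC(C[Se](=O)c3ccccc3)=C1C[C@@H]2[C@](C)(CC[C@H](OC(=O)/C(C)=C\C)[C@]2(C)OC(C)=O)CC1=O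
F5 | step 9 | 4β-acetoxy-3β-angeloyloxy-7α-(phenylselanyloxy)eudesm-11-en-8-one | C=C(C)[C@@]1(O[Se]c3ccccc3)C[C@@H]2[C@](C)(CC[C@H](OC(=O)/C(C)=C\C)[C@]2(C)OC(C)=O)CC1=O
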